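Retrosynthesis (gibberellane numbering): ring A is opened at C1–C10 and C2–C3, so the C1–C2 unit leaves as an acrylate. What remains is a ring B aldehyde in which C10 is the α-carbon of the C20 formyl group and C3 is an ester carbonyl of a methylmalonate on C5, 1,4 to C10 through C5–C4; this pairing lets a Michael/Dieckmann annulation close ring A (C1, C2, C3, C4, C5, C10).
Further cuts: C4–C5 (malonate Michael addition), C6–C7 (carbonylation), C10–C20 (conjugate addition), C13–C16 (vinyl radical closure of ring D), C8–C14 and C9–C11 (Diels–Alder reaction for ring C).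
Forward order: ring B (a 2-substituted cyclopentenone), ring C, ring D, the substituents of ring B, ring A (key step), then C3 reduction and ester cleavage.
Stereochemistry: C8 and C9 from a catalytic enantioselective Diels–Alder reaction; C13 from the geometry of the bridge; C5 and C6 by trans relay from a temporary C10 centre; C10 and C4 in the key step (face of the C10 enolate, choice between the two diastereotopic malonate esters); C3 by equatorial hydride delivery.
Key step: step 12

Remark: gibberellane numbering (C1–C20) is used for all intermediates, and the name stem gibberell-16-ene stands for the tetracyclic skeleton with the absolute configuration of the target; β = the face of H-5, H-9, C-18 and the C15–C16 bridge and α = the face of C-19 and C-20; the target is made as the open 20-aldehyde drawn, which may equilibrate with its 19,20-lactol.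

Step 1
Reactants: 1 cyclopentane-1,3-dione; 2 2,3-dibromoprop-1-ene
Product: 3 2-(2-bromoprop-2-en-1-yl)cyclopentane-1,3-dione
Conditions: KOH (1 equiv), H2O, 60 °C
Reagents that add atoms: none
Why: C-alkylation of the 1,3-dione enolate by the allylic bromide (SN2, the vinylic bromide is inert) is the standard aqueous allylation of cyclic 1,3-diones and creates no stereocenter.

Step 2
Reactants: 3 2-(2-bromoprop-2-en-1-yl)cyclopentane-1,3-dione
Product: 4 2-(2-bromoprop-2-en-1-yl)-3-(2-methylpropoxy)cyclopent-2-en-1-one
Conditions: i-BuOH, p-TsOH (cat.), toluene, reflux (Dean–Stark)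
Reagents that add atoms: 2-methylpropan-1-ol CC(C)CO
Why: Acid-catalysed enol ether formation from the 1,3-dione gives the vinylogous ester needed for the carbonyl transposition.

Step 3
Reactants: 4 2-(2-bromoprop-2-en-1-yl)-3-(2-methylpropoxy)cyclopent-2-en-1-one
Product: 6 2-(2-bromoprop-2-en-1-yl)cyclopent-2-en-1-one, via allylic alcohol 5 (not isolated)
Conditions: i-Bu2AlH, toluene, −78 °C; then 1 M HCl, THF, rt
Reagents that add atoms: none
Why: 1,2-Reduction of the vinylogous ester, then hydrolysis of the enol ether and β-elimination of water (reductive 1,3-carbonyl transposition of a 3-alkoxy enone), should give the 2-substituted cyclopentenone.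

Step 4
Reactants: 6 2-(2-bromoprop-2-en-1-yl)cyclopent-2-en-1-one; 7 buta-1,3-diene
Product: 8 (3aR,7aR)-7a-(2-bromoprop-2-en-1-yl)-2,3,3a,4,7,7a-hexahydro-1H-inden-1-one (cis-fused)
Conditions: 7 (excess), triflimide salt of the diphenylprolinol-derived B-(2-methylphenyl)oxazaborolidine (20 mol %, from the oxazaborolidine and Tf2NH; used as whichever enantiomer delivers (3aR,7aR)-8), CH2Cl2, −40 → −20 °C
Reagents that add atoms: none
Why: Catalytic enantioselective Diels–Alder reaction with a cationic oxazaborolidine Lewis acid: suprafacial addition across C8=C9 gives the cis ring fusion (H-9 cis to the bromoallyl group) and shielding of one enone face by the catalyst sets C8 and C9 (the sense of induction is to be established on the first run).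

Step 5
Reactants: 8 (3aR,7aR)-7a-(2-bromoprop-2-en-1-yl)-2,3,3a,4,7,7a-hexahydro-1H-inden-1-one
Product: 9 (1R,5S,8R)-9-methylidenetricyclo[6.2.1.0(1,5)]undecan-2-one (rings B, C and D: C5, C6, C8–C17; 6-oxo, 16-methylidene, H-9 β)
Conditions: Bu3SnH (slow addition), AIBN (cat.), toluene, 90 °C
Reagents that add atoms: none
Why: Vinyl radical cyclisation: the C16 radical closes 5-exo-trig onto C13 of the cyclohexene (kinetically preferred over 6-endo attack at C12), the C12 radical is reduced by Bu3SnH, and the short tether allows only the cis-bridged bicyclo[3.2.1]octane, which fixes C13.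

Step 6
Reactants: 9 (1R,5S,8R)-9-methylidenetricyclo[6.2.1.0(1,5)]undecan-2-one
Product: 10 rings B, C, D enone (6-oxo, C5=C10 double bond; 9-methylidenetricyclo[6.2.1.0(1,5)]undec-3-en-2-one)
Conditions: IBX (2-iodoxybenzoic acid), DMSO/toluene, 70 °C
Reagents that add atoms: none
Why: IBX dehydrogenation of a ketone to the enone can only go towards C5–C10 because C8 is quaternary.

Step 7
Reactants: 10 rings B, C, D enone
Product: 12 enol triflate (6-triflyloxy, C5=C6, 10β-CH2SiMe2(O-i-Pr), 10α-H), via magnesium enolate 11 (not isolated)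
Conditions: (i-PrO)Me2SiCH2MgCl, CuBr·SMe2 (10 mol %), THF, −78 → −40 °C; then PhNTf2, DMPU, −78 → 0 °C
Reagents that add atoms: (isopropoxydimethylsilyl)methylmagnesium chloride CC(C)O[Si](C)(C)C[Mg]Cl; N-phenylbis(trifluoromethanesulfonimide) O=S(=O)(N(c1ccccc1)S(=O)(=O)C(F)(F)F)C(F)(F)F
Why: Copper-catalysed 1,4-addition of the hydroxymethyl anion equivalent should occur at C10 on the face anti to the C9–C11 bond (β, the convex face of the cis-fused rings B and C), and O-triflation of the resulting enolate fixes the double bond at C5=C6.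

Step 8
Reactants: 12 enol triflate
Product: 13 methyl ester (C5=C6, 6-CO2Me = C7, 10β-CH2SiMe2(O-i-Pr))
Conditions: CO (1 atm), MeOH, Et3N, Pd(OAc)2 (5 mol %), PPh3 (10 mol %), DMF, 50 °C
Reagents that add atoms: carbon monoxide [C-]#[O+]; methanol CO
Why: Palladium-catalysed methoxycarbonylation of a vinyl triflate installs C7 on C6 and leaves the isolated 16-methylidene group untouched.

Step 9
Reactants: 13 methyl ester (C5=C6); 14 dimethyl malonate
Product: 16 triester (5α-C(CH3)(CO2Me)2, 5β-H, 6β-CO2Me, 6α-H, 10β-CH2SiMe2(O-i-Pr)), via potassium malonate enolate 15 (not isolated)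
Conditions: 14 (2 equiv), KOt-Bu (2 equiv), t-BuOH/THF, 50 °C; then MeI, 0 °C → rt
Reagents that add atoms: iodomethane CI
Why: Reversible Michael addition under alkoxide equilibration should place the malonate on C5 trans to the C10 substituent (α) and the C6 ester trans to it (β), the all-trans array, and C-methylation of the malonate anion then gives the C(CH3)(CO2Me)2 group, which is still achiral at C4.

Step 10
Reactants: 16 triester (10β-CH2SiMe2(O-i-Pr))
Product: 17 triester alcohol (10β-CH2OH)
Conditions: H2O2 (30 % aq), KF, KHCO3, THF/MeOH, rt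
Reagents that add atoms: hydrogen peroxide OO
Why: Tamao oxidation converts the alkoxysilyl C–Si bond into C–OH under mildly basic conditions that spare the esters and the 1,1-disubstituted alkene.

Step 11
Reactants: 17 triester alcohol
Product: 18 triester aldehyde (10β-CHO = C20, 5α-C(CH3)(CO2Me)2, 6β-CO2Me)
Conditions: Dess–Martin periodinane, NaHCO3, CH2Cl2, 0 °C → rt
Reagents that add atoms: none
Why: Dess–Martin oxidation of the primary alcohol gives the aldehyde under buffered, non-basic conditions; the configuration at C10 is irrelevant because C10 is enolised in the next step.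

Step 12
Reactants: 18 triester aldehyde; 19 allyl acrylate (prop-2-en-1-yl prop-2-enoate)
Product: 21 dimethyl 2-(allyloxycarbonyl)-3,20-dioxogibberell-16-ene-7,19-dioate (C2 epimers and enol form), via Michael adduct 20 (not isolated)
Conditions: 19 (3 equiv), KOt-Bu (1.5 equiv), THF, −78 → 0 °C; then dilute aq. HCl
Reagents that add atoms: none
Why: KOt-Bu deprotonates only C10 (the sole aldehyde α-hydrogen; C4 is quaternary and the ester α-hydrogen at C6 is far less acidic), the enolate adds through carbon to the acrylate (intermolecular Michael addition, C1–C10), and the new ester enolate at C2 acylates one malonate ester (Dieckmann condensation, C2–C3) with loss of methoxide, the product being held as its β-keto ester enolate. The closest known reaction type is the Michael–Dieckmann annulation of carbonyl α-carbanions with acrylates, including the base-catalysed Michael addition of α-branched aldehydes to acrylates. Ring A is closed in a 6-exo-trig mode through a chair that is trans-fused to ring B. C10 is controlled by the substrate: the acrylate should approach the enolate on the β face, anti to the malonate on C5 and to the C9–C11 bond, so that C1 becomes β and the formyl group α. C4 is created by the choice between the two diastereotopic esters: the chair that keeps the remaining CO2Me axial (α, syn to the axial formyl group, where the flat ester suffers less 1,3-diaxial strain than CH3 and can share the potassium ion with the aldehyde oxygen) and CH3 equatorial should lead to the 4α-carboxyl/4β-methyl arrangement. The step needs C- over O-alkylation, trapping of the C10 enolate before it expels methylmalonate by retro-Michael cleavage, and closure onto a malonate ester and not the C7 ester; low temperature with excess acrylate, the neopentyl position of the C7 ester and the bridged transition state that its attack would require should secure this.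

Step 13
Reactants: 21 dimethyl 2-(allyloxycarbonyl)-3,20-dioxogibberell-16-ene-7,19-dioate
Product: 23 dimethyl 3,20-dioxogibberell-16-ene-7,19-dioate (3-keto 20-aldehyde diester), via β-keto acid 22 (not isolated)
Conditions: Pd(PPh3)4 (5 mol %), HCO2H, Et3N, THF, rt
Reagents that add atoms: none
Why: Zerovalent palladium ionises only the allyl ester (Tsuji–Trost-type deallylation with formate as hydride donor), and the β-keto acid loses CO2 at room temperature, while the quaternary C19 methyl ester stays in place.

Step 14
Reactants: 23 dimethyl 3,20-dioxogibberell-16-ene-7,19-dioate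
Product: 24 dimethyl 20-(dimethylhydrazinylidene)-3-oxogibberell-16-ene-7,19-dioate (20-(N,N-dimethylhydrazone) of 23)
Conditions: Me2NNH2, MgSO4, CH2Cl2, rt
Reagents that add atoms: 1,1-dimethylhydrazine CN(C)N
Why: Hydrazone formation is much faster at the aldehyde than at the hindered C3 ketone, and the planar, hydride-inert C=N–NMe2 group masks C20 without adding bulk next to the axial C19 ester.

Step 15
Reactants: 24 dimethyl 20-(dimethylhydrazinylidene)-3-oxogibberell-16-ene-7,19-dioate
Product: 26 dimethyl 3β-hydroxy-20-oxogibberell-16-ene-7,19-dioate (dimethyl ester of the target), via hydroxy hydrazone 25 (not isolated)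
Conditions: K[s-Bu3BH] (K-Selectride), THF, −78 → −40 °C; H2O; then CuCl2, THF/pH 7 buffer, rt
Reagents that add atoms: water O
Why: The bulky borohydride should attack the C3 ketone along the equatorial (α) trajectory, as in the reduction of 4,4-disubstituted 3-oxo terpenoids to axial alcohols, giving the axial 3β-alcohol while hydrazone and esters are inert, and copper-assisted hydrolysis then frees the aldehyde.

Step 16
Reactants: 26 dimethyl 3β-hydroxy-20-oxogibberell-16-ene-7,19-dioate
Product: 27 3β-hydroxy-20-oxogibberell-16-ene-7,19-dioic acid (the target gibberellin)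
Conditions: n-PrSLi, HMPA, rt; then dilute aq. HCl to pH 3
Reagents that add atoms: none
Why: Thiolate SN2 demethylation at the O-methyl carbons is insensitive to the hindrance of the axial C19 ester and is too weakly basic to cause retro-aldol epimerisation of the 3β-hydroxy ester.

Compound list
1 | cyclopentane-1,3-dione | O=C1CCC(=O)C1 | starting material
2 | 2,3-dibromoprop-1-ene | C=C(Br)CBr | starting material
3 | 2-(2-bromoprop-2-en-1-yl)cyclopentane-1,3-dione | C=C(Br)CC1C(=O)CCC1=O | intermediate
4 | 2-(2-bromoprop-2-en-1-yl)-3-(2-methylpropoxy)cyclopent-2-en-1-one | C=C(Br)CC1=C(OCC(C)C)CCC1=O | intermediate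
5 | 2-(2-bromoprop-2-en-1-yl)-3-(2-methylpropoxy)cyclopent-2-en-1-ol (racemic, not isolated) | C=C(Br)CC1=C(OCC(C)C)CCC1O | intermediate
6 | 2-(2-bromoprop-2-en-1-yl)cyclopent-2-en-1-one | C=C(Br)CC1=CCCC1=O | intermediate
7 | buta-1,3-diene | C=CC=C | starting material
8 | (3aR,7aR)-7a-(2-bromoprop-2-en-1-yl)-2,3,3a,4,7,7a-hexahydro-1H-inden-1-one | C=C(Br)C[C@]12CC=CC[C@H]1CCC2=O | intermediate
9 | (1R,5S,8R)-9-methylidenetricyclo[6.2.1.0(1,5)]undecan-2-one (rings B, C, D; 6-oxo) | C=C1C[C@]23C[C@H]1CC[C@H]2CCC3=O | intermediate
10 | rings B, C, D enone (6-oxo, C5=C10) | C=C1C[C@]23C[C@H]1CC[C@H]2C=CC3=O | intermediate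
11 | chloromagnesium enolate of the 10β-silylmethyl ketone (not isolated) | C=C1C[C@]23C[C@H]1CC[C@H]2[C@H](C[Si](C)(C)OC(C)C)C=C3O[Mg]Cl | intermediate
12 | enol triflate (6-OTf, C5=C6, 10β-CH2SiMe2(O-i-Pr)) | C=C1C[C@]23C[C@H]1CC[C@H]2[C@H](C[Si](C)(C)OC(C)C)C=C3OS(=O)(=O)C(F)(F)F | intermediate
13 | methyl ester (C5=C6, 6-CO2Me, 10β-CH2SiMe2(O-i-Pr)) | C=C1C[C@]23C[C@H]1CC[C@H]2[C@H](C[Si](C)(C)OC(C)C)C=C3C(=O)OC | intermediate
14 | dimethyl malonate | COC(=O)CC(=O)OC | starting material
15 | potassium enolate of the 5α-malonate adduct (not isolated) | C=C1C[C@]23C[C@H]1CC[C@H]2[C@H](C[Si](C)(C)OC(C)C)[C@@H](C(C(=O)OC)=C(OC)O[K])[C@@H]3C(=O)OC | intermediate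
16 | triester (5α-C(CH3)(CO2Me)2, 6β-CO2Me, 10β-CH2SiMe2(O-i-Pr)) | C=C1C[C@]23C[C@H]1CC[C@H]2[C@H](C[Si](C)(C)OC(C)C)[C@@H](C(C)(C(=O)OC)C(=O)OC)[C@@H]3C(=O)OC | intermediate
17 | triester alcohol (10β-CH2OH) | C=C1C[C@]23C[C@H]1CC[C@H]2[C@H](CO)[C@@H](C(C)(C(=O)OC)C(=O)OC)[C@@H]3C(=O)OC | intermediate
18 | triester aldehyde (10β-CHO, 5α-C(CH3)(CO2Me)2, 6β-CO2Me) | C=C1C[C@]23C[C@H]1CC[C@H]2[C@H](C=O)[C@@H](C(C)(C(=O)OC)C(=O)OC)[C@@H]3C(=O)OC | intermediate
19 | allyl acrylate (prop-2-en-1-yl prop-2-enoate) | C=CC(=O)OCC=C | starting material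
20 | Michael adduct (10α-CHO, 10β-CH2CH2CO2allyl; not isolated) | C=C1C[C@]23C[C@H]1CC[C@H]2[C@](C=O)(CCC(=O)OCC=C)[C@@H](C(C)(C(=O)OC)C(=O)OC)[C@@H]3C(=O)OC | intermediate
21 | dimethyl 2-(allyloxycarbonyl)-3,20-dioxogibberell-16-ene-7,19-dioate (ring A β-keto ester, C2 unassigned) | C=C1C[C@]23C[C@H]1CC[C@H]2[C@]1(C=O)CC(C(=O)OCC=C)C(=O)[C@@](C)(C(=O)OC)[C@H]1[C@@H]3C(=O)OC | intermediate
22 | dimethyl 2-carboxy-3,20-dioxogibberell-16-ene-7,19-dioate (β-keto acid, not isolated) | C=C1C[C@]23C[C@H]1CC[C@H]2[C@]1(C=O)CC(C(=O)O)C(=O)[C@@](C)(C(=O)OC)[C@H]1[C@@H]3C(=O)OC | intermediate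
23 | dimethyl 3,20-dioxogibberell-16-ene-7,19-dioate (3-keto 20-aldehyde diester) | C=C1C[C@]23C[C@H]1CC[C@H]2[C@]1(C=O)CCC(=O)[C@@](C)(C(=O)OC)[C@H]1[C@@H]3C(=O)OC | intermediate
24 | dimethyl 20-(dimethylhydrazinylidene)-3-oxogibberell-16-ene-7,19-dioate (20-(N,N-dimethylhydrazone) of 23) | C=C1C[C@]23C[C@H]1CC[C@H]2[C@]1(/C=N/N(C)C)CCC(=O)[C@@](C)(C(=O)OC)[C@H]1[C@@H]3C(=O)OC | intermediate
25 | dimethyl 20-(dimethylhydrazinylidene)-3β-hydroxygibberell-16-ene-7,19-dioate (not isolated) | C=C1C[C@]23C[C@H]1CC[C@H]2[C@]1(/C=N/N(C)C)CC[C@H](O)[C@@](C)(C(=O)OC)[C@H]1[C@@H]3C(=O)OC | intermediate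
26 | dimethyl 3β-hydroxy-20-oxogibberell-16-ene-7,19-dioate (dimethyl ester of the target) | C=C1C[C@]23C[C@H]1CC[C@H]2[C@]1(C=O)CC[C@H](O)[C@@](C)(C(=O)OC)[C@H]1[C@@H]3C(=O)OC | intermediate
27 | 3β-hydroxy-20-oxogibberell-16-ene-7,19-dioic acid (the target gibberellin) | C=C1C[C@]23C[C@H]1CC[C@H]2[C@]1(C=O)CC[C@H](O)[C@@](C)(C(=O)O)[C@H]1[C@@H]3C(=O)O | target

Total step count: 16. Longest linear sequence: 16 steps (from 1).

Steps most likely to fail

Step 12. The C10 enolate may fragment by retro-Michael loss of the methylmalonate unit before it is intercepted by the acrylate, and the closure may discriminate poorly between the two ester groups. The fallback sets out from 18 and comes back to the route at 21. Aldehyde 18 is condensed with pyrrolidine (toluene, Dean–Stark) to the pyrrolidine enamine F1, a neutral C10 nucleophile that cannot expel the malonate. Stork enamine alkylation of F1 with 19 in refluxing MeCN, then hydrolysis with aqueous AcOH, gives the Michael adduct 20, which is now isolated. A separate Dieckmann condensation (KOt-Bu, THF, −40 °C) then closes ring A to 21.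

Step 4. The α-substituted enone may react too slowly with unactivated butadiene, so that an uncatalysed or diene-polymerising background pathway erodes conversion and enantioselectivity. The fallback sets out from 7 (with commercial cyclopent-2-en-1-one) and comes back at 8. The unsubstituted enone, a much better dienophile for this catalyst type, is used in the same kind of enantioselective Diels–Alder reaction, with the triflimide salt of the (S)-diphenylprolinol-derived B-(2-methylphenyl)oxazaborolidine, to give cis-(3aR,7aS)-2,3,3a,4,7,7a-hexahydro-1H-inden-1-one F2. Angular alkylation of its more substituted potassium enolate (KOt-Bu, t-BuOH) with 2 on the convex face then gives 8.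

Step 5. Regiocontrol of the radical closure may be lost, either by 6-endo attack at C12 or by homoallyl rearrangement to the bicyclo[2.2.2]octane, or the vinyl radical may be reduced before it cyclises. The fallback sets out from 6 and comes back at 9. The Diels–Alder reaction of 6 is run with commercial 2-(trimethylsilyloxy)buta-1,3-diene under the catalyst of step 4 (enantiomer chosen for the required face) and gives the silyl enol ether F3, with the silyloxy group on C12, para to C8. Palladium-catalysed intramolecular α-alkenylation of the enol ether (Pd2(dba)3, t-Bu3P, CsF) joins C13 to C16 at the only nucleophilic carbon and gives the diketone F4. The less hindered C12 ketone is converted into the tosylhydrazone F5 (TsNHNH2, EtOH), and reduction with catecholborane/NaOAc removes it to give 9.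

Further compounds
F1 | step 12 | pyrrolidine enamine of aldehyde 18 (C10=C20–N) | C=C1C[C@]23C[C@H]1CC[C@H]2C(=CN1CCCC1)[C@@H](C(C)(C(=O)OC)C(=O)OC)[C@@H]3C(=O)OC
F2 | step 4 | (3aR,7aS)-2,3,3a,4,7,7a-hexahydro-1H-inden-1-one | [C@H]12CC=CC[C@H]1CCC2=O
F3 | step 5 | (3aR,7aR)-7a-(2-bromoprop-2-en-1-yl)-5-(trimethylsilyloxy)-2,3,3a,4,7,7a-hexahydro-1H-inden-1-one | C=C(Br)C[C@]12CC=C(O[Si](C)(C)C)C[C@H]1CCC2=O
F4 | step 5 | rings B, C, D diketone (6,12-dioxo analogue of 9) | C=C1C[C@]23C[C@H]1C(=O)C[C@H]2CCC3=O
F5 | step 5 | 12-tosylhydrazone of the diketone | C=C1C[C@]23C[C@H]1C(=NNS(=O)(=O)c1ccc(C)cc1)C[C@H]2CCC3=O
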